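The lactone ring (C1, O2, C3, C4, C4a, C8a) is opened at O2–C3. C3 is a carbinol carbon esterified by the ring's own C1 carboxyl and bonded to C1', so C3–C1'–C2' can serve as an allyl unit. An iridium–phosphoramidite catalyst ionises a linear (E)-allyl carbonate placed ortho to a free benzoic acid, and the carboxylate closes the six-membered ring at the substituted allyl terminus. One operation forms O2–C3, sets C3 and leaves a vinyl group on C3. Cross-metathesis with a chiral-pool alkenol (C9' from (S)-1,2-epoxybutane) then adds C2'–C11'. Alkene saturation and debenzylation finish the synthesis.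

Key step: step 6

Assumption: atoms are labelled by isochromanone numbering (C1 carbonyl, O2, C3, C4, C4a–C8a; side chain C1'–C11'), and the target is read as 3R,9'S. The vinyl lactone is 3S with the same spatial arrangement, because vinyl outranks C4 while the saturated chain does not. The terminal CH2 of the C3 vinyl group leaves as ethene in step 8, so the alkenol must supply ten carbons (C2'–C11'), which is why an eleven-carbon alkenol is used. Compound 2 is used as its commercial THF solution.

Step 1
Reactants: 1 3,5-bis(benzyloxy)benzyl bromide; 2 vinylmagnesium bromide (CH2=CHMgBr)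
Product: 3 1-allyl-3,5-bis(benzyloxy)benzene
Conditions: 2 (1.5 equiv), CuI (10 mol%), THF, −20 °C to rt
Reagents that add atoms: none
Why: Copper-catalysed Kumada-type sp3–sp2 coupling of a benzylic bromide with a vinyl Grignard reagent is a standard route to allylarenes, and aryl benzyl ethers are inert to the reagent at this temperature.

Step 2
Reactants: 3 1-allyl-3,5-bis(benzyloxy)benzene
Product: 5 2-allyl-4,6-bis(benzyloxy)benzaldehyde, via aryl iminium dichlorophosphate 4 (not isolated)
Conditions: POCl3, DMF, 0 to 70 °C; then H2O, 0 °C to rt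
Reagents that add atoms: N,N-dimethylformamide CN(C)C=O; water O
Why: Vilsmeier–Haack formylation should take the ring position next to the allyl group, which is activated ortho and para by the two benzyloxy groups and is less crowded than the position between them, as with orcinol diethers; the isolated alkene and the benzyl ethers tolerate the reagent.

Step 3
Reactants: 6 (Z)-but-2-ene-1,4-diol
Product: 7 (Z)-but-2-ene-1,4-diyl dimethyl bis(carbonate)
Conditions: ClCO2Me (2.5 equiv), pyridine, CH2Cl2, 0 °C to rt
Reagents that add atoms: methyl chloroformate COC(=O)Cl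
Why: Acylation of two primary hydroxyls with a chloroformate under pyridine is routine, and the alkene geometry of this symmetrical metathesis partner is of no consequence.

Step 4
Reactants: 5 2-allyl-4,6-bis(benzyloxy)benzaldehyde; 7 (Z)-but-2-ene-1,4-diyl dimethyl bis(carbonate)
Product: 8 (E)-4-[3,5-bis(benzyloxy)-2-formylphenyl]but-2-en-1-yl methyl carbonate
Conditions: 7 (3 equiv), second-generation Grubbs catalyst (H2IMes)(PCy3)Cl2Ru=CHPh (5 mol%), CH2Cl2, 40 °C
Reagents that add atoms: none
Why: Olefin cross-metathesis of a terminal allylarene with an excess of a symmetrical cis-butenediol derivative is well established, tolerates the aldehyde and should give mainly the E-alkene under thermodynamic control; the neutral aldehyde is purified here so that only E-configured material reaches step 6.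

Step 5
Reactants: 8 (E)-4-[3,5-bis(benzyloxy)-2-formylphenyl]but-2-en-1-yl methyl carbonate
Product: 9 2,4-bis(benzyloxy)-6-[(E)-4-(methoxycarbonyloxy)but-2-en-1-yl]benzoic acid
Conditions: NaClO2, NaH2PO4, 2-methylbut-2-ene, t-BuOH/H2O, rt
Reagents that add atoms: sodium chlorite [Na+].[O-]Cl=O
Why: Pinnick (Lindgren–Kraus) oxidation turns hindered, electron-rich benzaldehydes into benzoic acids under buffered conditions that spare the allylic carbonate, the alkene and the benzyl ethers, with 2-methylbut-2-ene trapping hypochlorous acid before it can chlorinate the ring.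

Step 6
Reactants: 9 2,4-bis(benzyloxy)-6-[(E)-4-(methoxycarbonyloxy)but-2-en-1-yl]benzoic acid
Product: 10 (3S)-6,8-bis(benzyloxy)-3-vinylisochroman-1-one
Conditions: [Ir(cod)Cl]2 (2 mol%), (Ra,Rc,Rc)-L (4 mol%), TBD (10 mol%), THF (0.05 M), rt, AcOH quench at full conversion; L = O,O'-(1,1'-binaphthalene-2,2'-diyl) N,N-bis(1-phenylethyl)phosphoramidite, TBD = 1,5,7-triazabicyclo[4.4.0]dec-5-ene
Reagents that add atoms: none
Why: Proposed new method: the cyclometalated monovalent iridium–phosphoramidite complex ionises the linear carbonate with loss of CO2 and methoxide to a trivalent iridium allyl complex spanning C3, C1' and C2'; the methoxide deprotonates the benzoic acid and the carboxylate attacks C3 on the face opposite the metal to form O2–C3. The closest known reaction type is iridium–phosphoramidite branched-selective allylic substitution by O-nucleophiles (intermolecular esterification with carboxylates, and ring closures by alkoxides or amines to 2-vinyl heterocycles); closure by a benzoate to a six-membered lactone is not established, hence the label. The ring (C1, O2, C3, C4, C4a, C8a) closes in a 6-exo sense with the vinyl group left outside the ring. C3 is set by the chiral ligand, which fixes the face of the syn allyl complex formed from the E-alkene; the (Ra,Rc,Rc) ligand is chosen by analogy with the facial sense of this catalyst family in intermolecular O- and N-allylations and should give 3S, the mirror-image ligand being the remedy if the tethered case responds oppositely. The step needs branched regioselectivity and one allyl face: attack at C2' would require an eight-membered ring, so the tether and the metal's preference for the substituted terminus point the same way. Substoichiometric base, dilution and a prompt quench keep methoxide protonated, suppress intermolecular esterification and limit re-ionisation of the allylic lactone, whose benzoate is a much poorer leaving group than carbonate.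

Step 7
Reactants: 11 7-bromohept-1-ene; 12 (S)-1,2-epoxybutane
Product: 14 (S)-undec-10-en-3-ol, via hept-6-enylmagnesium bromide 13 (not isolated)
Conditions: Mg, THF, rt; then CuI (10 mol%), 12, −30 to 0 °C; then H2O
Reagents that add atoms: none
Why: Copper-catalysed opening of a terminal epoxide by a primary alkyl Grignard reagent occurs at the unsubstituted carbon, so the C–O stereocentre of 12 is carried unchanged into C9' (S), and the eleven-carbon alkenol holds C2'–C11' plus the CH2 that is lost in step 8.

Step 8
Reactants: 10 (3S)-6,8-bis(benzyloxy)-3-vinylisochroman-1-one; 14 (S)-undec-10-en-3-ol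
Product: 15 (3S)-6,8-bis(benzyloxy)-3-[(1E,9S)-9-hydroxyundec-1-en-1-yl]isochroman-1-one
Conditions: 14 (3 equiv), second-generation Hoveyda–Grubbs catalyst (H2IMes)Cl2Ru(=CH-C6H4-2-OiPr) (5 mol%), 1,4-benzoquinone (10 mol%), CH2Cl2, 40 °C
Reagents that add atoms: none
Why: Olefin cross-metathesis between the slowly homodimerising allylic lactone olefin and an excess of an unhindered terminal alkenol should favour the cross product with loss of ethene; the remote hydroxyl is tolerated, benzoquinone suppresses ruthenium hydride migration of the double bond toward C3, and the alkene geometry is irrelevant because step 9 removes it.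

Step 9
Reactants: 15 (3S)-6,8-bis(benzyloxy)-3-[(1E,9S)-9-hydroxyundec-1-en-1-yl]isochroman-1-one
Product: 16 (3R)-6,8-bis(benzyloxy)-3-[(9S)-9-hydroxyundecyl]isochroman-1-one
Conditions: 2-nitrobenzenesulfonyl hydrazide (excess), Et3N, CH2Cl2, rt
Reagents that add atoms: none
Why: Diimide reduction transfers hydrogen concertedly to the unpolarised alkene and cannot cleave the allylic C3–O2 bond or the benzyl ethers, a risk that hydrogenation over palladium would carry at this stage; the descriptor at C3 changes to R only because the chain now ranks below C4.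

Step 10
Reactants: 16 (3R)-6,8-bis(benzyloxy)-3-[(9S)-9-hydroxyundecyl]isochroman-1-one
Product: 17 (3R)-6,8-dihydroxy-3-[(9S)-9-hydroxyundecyl]isochroman-1-one
Conditions: H2 (1 atm), Pd/C (10%), EtOAc, rt
Reagents that add atoms: none
Why: Hydrogenolysis of aryl benzyl ethers over palladium on carbon is routine, and with the alkene already saturated the C3–O2 bond is neither allylic nor benzylic, so the lactone and both stereocentres are untouched.

Compound list
1 | 3,5-bis(benzyloxy)benzyl bromide | BrCc1cc(OCc2ccccc2)cc(OCc2ccccc2)c1 | starting material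
2 | vinylmagnesium bromide | C=C[Mg]Br | starting material
3 | 1-allyl-3,5-bis(benzyloxy)benzene | C=CCc1cc(OCc2ccccc2)cc(OCc2ccccc2)c1 | intermediate
4 | N-[2-allyl-4,6-bis(benzyloxy)benzylidene]-N-methylmethanaminium dichlorophosphate | C=CCc1cc(OCc2ccccc2)cc(OCc2ccccc2)c1C=[N+](C)C.[O-]P(=O)(Cl)Cl | intermediate
5 | 2-allyl-4,6-bis(benzyloxy)benzaldehyde | C=CCc1cc(OCc2ccccc2)cc(OCc2ccccc2)c1C=O | intermediate
6 | (Z)-but-2-ene-1,4-diol | OC/C=C\CO | starting material
7 | (Z)-but-2-ene-1,4-diyl dimethyl bis(carbonate) | COC(=O)OC/C=C\COC(=O)OC | intermediate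
8 | (E)-4-[3,5-bis(benzyloxy)-2-formylphenyl]but-2-en-1-yl methyl carbonate | COC(=O)OC/C=C/Cc1cc(OCc2ccccc2)cc(OCc2ccccc2)c1C=O | intermediate
9 | 2,4-bis(benzyloxy)-6-[(E)-4-(methoxycarbonyloxy)but-2-en-1-yl]benzoic acid | COC(=O)OC/C=C/Cc1cc(OCc2ccccc2)cc(OCc2ccccc2)c1C(=O)O | intermediate
10 | (3S)-6,8-bis(benzyloxy)-3-vinylisochroman-1-one | C=C[C@@H]1Cc2cc(OCc3ccccc3)cc(OCc3ccccc3)c2C(=O)O1 | intermediate
11 | 7-bromohept-1-ene | C=CCCCCCBr | starting material
12 | (S)-1,2-epoxybutane | CC[C@H]1CO1 | starting material
13 | hept-6-enylmagnesium bromide | C=CCCCCC[Mg]Br | intermediate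
14 | (S)-undec-10-en-3-ol | CC[C@H](O)CCCCCCC=C | intermediate
15 | (3S)-6,8-bis(benzyloxy)-3-[(1E,9S)-9-hydroxyundec-1-en-1-yl]isochroman-1-one | CC[C@H](O)CCCCCC/C=C/[C@@H]1Cc2cc(OCc3ccccc3)cc(OCc3ccccc3)c2C(=O)O1 | intermediate
16 | (3R)-6,8-bis(benzyloxy)-3-[(9S)-9-hydroxyundecyl]isochroman-1-one | CC[C@H](O)CCCCCCCC[C@@H]1Cc2cc(OCc3ccccc3)cc(OCc3ccccc3)c2C(=O)O1 | intermediate
17 | (3R)-6,8-dihydroxy-3-[(9S)-9-hydroxyundecyl]isochroman-1-one | CC[C@H](O)CCCCCCCC[C@@H]1Cc2cc(O)cc(O)c2C(=O)O1 | target

Total step count: 10. Longest linear sequence: 8 steps (steps 1, 2, 4, 5, 6, 8, 9, 10); steps 3 and 7 make the two metathesis partners.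

Steps most likely to fail

Step 6 (labelled step). The closure may suffer from slow turnover in the presence of the free acid, from poor facial selectivity, or from erosion of configuration by re-ionisation of the allylic lactone. The fallback sets out from 9, returns at 10 and uses only known chemistry, with C3 set by Sharpless asymmetric epoxidation. Acid 9 is methylated (MeI, K2CO3, DMF) to methyl 2,4-bis(benzyloxy)-6-[(E)-4-(methoxycarbonyloxy)but-2-en-1-yl]benzoate F1. Methanolysis of the carbonate (K2CO3, MeOH, 0 °C) gives methyl 2,4-bis(benzyloxy)-6-[(E)-4-hydroxybut-2-en-1-yl]benzoate F2. Epoxidation with Ti(OiPr)4, L-(+)-diethyl tartrate and t-BuOOH (4 Å sieves, CH2Cl2, −20 °C) should give methyl 2,4-bis(benzyloxy)-6-{[(2S,3S)-3-(hydroxymethyl)oxiran-2-yl]methyl}benzoate F3. Iodination (I2, PPh3, imidazole) gives methyl 2,4-bis(benzyloxy)-6-{[(2S,3R)-3-(iodomethyl)oxiran-2-yl]methyl}benzoate F4. Reductive opening with Zn in EtOH at 60 °C breaks only the C–O bond next to the iodide and gives methyl 2,4-bis(benzyloxy)-6-[(2S)-2-hydroxybut-3-en-1-yl]benzoate F5, whose carbinol carbon is the future C3. Catalytic NaH in THF then closes the lactone to 10.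

Step 4. The cross-metathesis may give incomplete E selectivity, homodimer, or migration of the allyl double bond into conjugation with the ring, and Z-configured material would erode the selectivity of step 6. The fallback sets out from 1, returns at 8 and uses an alkene of defined geometry. Suzuki–Miyaura coupling of 1 with commercial (E)-3-(tert-butyldimethylsilyloxy)prop-1-enylboronic acid pinacol ester (Pd(dppf)Cl2, K3PO4, THF/H2O, 60 °C; zerovalent palladium cycle, alkene geometry retained) gives tert-butyl{[(E)-4-(3,5-bis(benzyloxy)phenyl)but-2-en-1-yl]oxy}dimethylsilane F6. Bu4NF in THF gives (E)-4-[3,5-bis(benzyloxy)phenyl]but-2-en-1-ol F7. ClCO2Me and pyridine give (E)-4-[3,5-bis(benzyloxy)phenyl]but-2-en-1-yl methyl carbonate F8. Vilsmeier formylation (POCl3, DMF; then H2O) proceeds through N-{2,4-bis(benzyloxy)-6-[(E)-4-(methoxycarbonyloxy)but-2-en-1-yl]benzylidene}-N-methylmethanaminium dichlorophosphate F9 and gives 8.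

Step 8. The metathesis may stall at the oxygen-substituted allylic olefin, or ruthenium hydride species may move the double bond toward C3 and scramble that centre. The fallback sets out from 10 and 12, returns at 16 and forms C2'–C3' as an sp3–sp3 bond without touching C3. Commercial pent-4-enylmagnesium bromide (CH2=CH(CH2)3MgBr) opens 12 under CuI catalysis to (S)-non-8-en-3-ol F10. Radical anti-Markovnikov addition of HBr (dibenzoyl peroxide, hexane, 0 °C) gives (S)-9-bromononan-3-ol F11. Hydroboration of 10 with 9-BBN-H (THF, rt) gives (3R)-6,8-bis(benzyloxy)-3-[2-(9-borabicyclo[3.3.1]nonan-9-yl)ethyl]isochroman-1-one F12. Alkyl–alkyl Suzuki coupling of F12 with F11 (Pd(OAc)2, PCy3, K3PO4·H2O, THF, rt) delivers 16 directly, so steps 8 and 9 are both bypassed.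

Further compounds
F1 | step 6 | methyl 2,4-bis(benzyloxy)-6-[(E)-4-(methoxycarbonyloxy)but-2-en-1-yl]benzoate | COC(=O)OC/C=C/Cc1cc(OCc2ccccc2)cc(OCc2ccccc2)c1C(=O)OC
F2 | step 6 | methyl 2,4-bis(benzyloxy)-6-[(E)-4-hydroxybut-2-en-1-yl]benzoate | OC/C=C/Cc1cc(OCc2ccccc2)cc(OCc2ccccc2)c1C(=O)OC
F3 | step 6 | methyl 2,4-bis(benzyloxy)-6-{[(2S,3S)-3-(hydroxymethyl)oxiran-2-yl]methyl}benzoate | OC[C@@H]1O[C@H]1Cc2cc(OCc3ccccc3)cc(OCc3ccccc3)c2C(=O)OC
F4 | step 6 | methyl 2,4-bis(benzyloxy)-6-{[(2S,3R)-3-(iodomethyl)oxiran-2-yl]methyl}benzoate | IC[C@@H]1O[C@H]1Cc2cc(OCc3ccccc3)cc(OCc3ccccc3)c2C(=O)OC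
F5 | step 6 | methyl 2,4-bis(benzyloxy)-6-[(2S)-2-hydroxybut-3-en-1-yl]benzoate | C=C[C@@H](O)Cc1cc(OCc2ccccc2)cc(OCc2ccccc2)c1C(=O)OC
F6 | step 4 | tert-butyl{[(E)-4-(3,5-bis(benzyloxy)phenyl)but-2-en-1-yl]oxy}dimethylsilane | CC(C)(C)[Si](C)(C)OC/C=C/Cc1cc(OCc2ccccc2)cc(OCc2ccccc2)c1
F7 | step 4 | (E)-4-[3,5-bis(benzyloxy)phenyl]but-2-en-1-ol | OC/C=C/Cc1cc(OCc2ccccc2)cc(OCc2ccccc2)c1
F8 | step 4 | (E)-4-[3,5-bis(benzyloxy)phenyl]but-2-en-1-yl methyl carbonate | COC(=O)OC/C=C/Cc1cc(OCc2ccccc2)cc(OCc2ccccc2)c1
F9 | step 4 | N-{2,4-bis(benzyloxy)-6-[(E)-4-(methoxycarbonyloxy)but-2-en-1-yl]benzylidene}-N-methylmethanaminium dichlorophosphate | COC(=O)OC/C=C/Cc1cc(OCc2ccccc2)cc(OCc2ccccc2)c1C=[N+](C)C.[O-]P(=O)(Cl)Cl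
F10 | step 8 | (S)-non-8-en-3-ol | CC[C@H](O)CCCCC=C
F11 | step 8 | (S)-9-bromononan-3-ol | CC[C@H](O)CCCCCCBr
F12 | step 8 | (3R)-6,8-bis(benzyloxy)-3-[2-(9-borabicyclo[3.3.1]nonan-9-yl)ethyl]isochroman-1-one | B1(CC[C@@H]2Cc3cc(OCc4ccccc4)cc(OCc4ccccc4)c3C(=O)O2)C2CCCC1CCC2
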